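# The target (22) by de novo construction of ring A on a chiral pyranylidene chromium carbene

## Analysis of the target

The target (22) is an isoflavan quinone. A chroman, made of benzene ring A fused to dihydropyran ring C (O1, C2, C3, C4, C4a, C8a), carries at C3 a 2,3-dimethoxy-1,4-benzoquinone (ring B) bonded through C1′. Ring A holds methoxy groups on C6 and C7 and the ring oxygen O1 on C8a. Ring B has carbonyls at C2′ and C5′ and methoxy groups at C3′ and C4′. The only stereocentre is C3 (S), a methine between the two methylene groups C2 and C4. It has no partner stereocentre and no neighbouring functional group, so its configuration must come from a reagent or catalyst. The quinone is electrophilic, redox-active and base-sensitive. In 22 the C3–H bond is allylic to C1′=C6′ and vinylogously alpha to the C5′ carbonyl, so enolisation towards a quinone methide would racemise the compound. The difficulty is therefore enantiocontrol at an isolated benzylic-type methine, together with six oxygen functions on two rings that must end up differentiated with little protecting-group traffic. The strategy rests on ring A (C4a, C5, C6, C7, C8, C8a): O1 on C8a and the oxygen on C6 are para to each other, C7 next to C6 is oxygenated, and C5 and C8 carry hydrogen. This is the pattern formed when an alkoxycarbene carbon (C8a), a carbonyl ligand (C6) and an oxygenated terminal alkyne (C7, C8) are joined onto an alkene (C4a=C5).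

## Retrosynthetic reasoning

**22 to 21.** The quinone is taken back to phenol 21: the C5′ oxygen is removed and C2′=O becomes the phenolic OH. The forward step is a para-selective phenol oxidation. In 21 the only free position para to the hydroxyl is C5′, so regiochemistry is fixed by the substitution pattern. The oxidation is placed last and run near neutral pH because of the racemisation risk at C3 in 22.

**21 to 20 to 19.** Two functional-group changes follow. The O2′ hydroxyl is returned to its methoxymethyl acetal (20) and the C6 methyl ether to a free phenol (19). The C6 oxygen is a phenol in 19 because the ring-forming step delivers it in that form. The O2′ acetal is kept until after the methylation so that only the C6 oxygen is alkylated.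

**19 to 14 and 17 (the key disconnection).** Ring A is dismantled by cutting C8a–C8, C7–C6 and C6–C5. C8a returns to the carbene carbon of 14, C4a and C5 to its exocyclic alkene, C7 and C8 to alkyne 17, and C6 to a carbonyl ligand of 14. Cutting here, and not at C3–C1′ or inside ring C, keeps all bond formation away from the stereocentre, which sits two atoms from the nearest reacting carbon. The oxygen pattern of ring A (O1, OH at C6, OMe at C7, H at C5 and C8) then follows from the mechanism and needs no directing groups. The forward reaction must insert 17 with the correct orientation, take up a carbonyl ligand, and close the six-membered ring onto the methylene carbon. The arene is first formed as complex 18 and is freed from the metal by air.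

**17 to 15.** The volatile alkyne 17 is traced to acetal 15 by twofold elimination, through acetylide 16.

**14 to 11.** The exocyclic C=CH2 unit (future C4a=C5) is disconnected at its carbon–carbon double bond. The methylene carbon is added to the acidic alpha position of the saturated carbene 11 through anion 12 and amine 13. The stereocentre is not alpha to the carbene and is not touched.

**11 to 10.** The carbene ring is opened at the O–C(carbene) bond (future O1–C8a). This gives alkynol 10, whose terminal alkyne carbon becomes the carbene carbon on a zerovalent chromium carbonyl fragment. Ring C of the target is thus formed here, as an oxacyclohexylidene ligand.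

**10 to 8 to 7.** Removing the terminal alkyne carbon gives lactol 8 (open form 9), and raising the oxidation level gives lactone 7. The forward steps are a partial reduction and a one-carbon alkynylation. Neither can epimerise the stereocentre, which is beta to the carbonyl.

**7 to 5 and 6.** The bond between the stereocentre and ring B (future C3–C1′) is cut. This gives boronic acid 5 and butenolide 6. The stereocentre is set here, on the smallest possible prochiral acceptor, by a catalytic conjugate arylation under chiral bisphosphine control. The enantiomeric purity can be measured and secured at 7, before any chromium chemistry.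

**5 to 2 to 1.** The carbon–boron bond is traced to the arene C–H bond ortho to the acetal oxygen of 2, through aryllithium 3 and borate 4. Ether 2 comes from phenol 1. The acetal both directs the metalation and masks the oxygen that later becomes the C2′ carbonyl.

## Alternatives that were turned down

**Alternative 1: quinone–chromene cycloaddition under a chiral Lewis acid, then opening of a pterocarpan.**
- Disconnection: C3–C1′ is cut, and a temporary C4–O bond to the C2′ oxygen is accepted. This leads back to 6,7-dimethoxy-2H-chromene (A1) and 2,3-dimethoxy-1,4-benzoquinone (A2).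
- Forward key step: C3 of A1 attacks the Lewis-acid-activated quinone A2. The benzylic cation at C4 is captured by the quinone oxygen, closing a cis-fused dihydrofuran to give pterocarpan A3. Reductive cleavage of the benzylic C4–O bond would give hydroquinone A4, and mild oxidation would give 22.
- For: it is very short and convergent. Ring B arrives with all four oxygens in place and at almost the right oxidation level.
- Against: absolute configuration depends on a chiral Lewis acid distinguishing the faces of a cyclic styrene in a stepwise cationic process, usually with a stoichiometric chiral promoter and with selectivity that is hard to predict for this pair. Competing [2+2] and rearranged adducts are inherent to the cationic pathway. The benzylic hydrogenolysis must be run on an air-sensitive hydroquinone.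
- Comparison: on step economy this alternative is clearly stronger (a few steps against twelve). The chosen route offers in exchange a stereocentre set by a broadly reliable catalytic conjugate arylation on a simple lactone, checked at 7 and independent of the electronics of ring A.

**Alternative 2: aminocatalytic annulation of an ortho-quinone methide with an arylacetaldehyde.**
- Disconnection: C3–C4 and O1–C2 are cut. This gives aldehyde A5 and sulfone A6, the precursor of the ring A ortho-quinone methide.
- Forward key step: base releases the quinone methide from A6. The chiral enamine of A5 adds to form C3–C4, and the phenoxide closes O1–C2 to give lactol A7. Deoxygenation at C2, debenzylation and phenol oxidation would follow.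
- For: both rings come from oxygenated aromatic feedstocks. The key step needs no metal and belongs to a known reaction class. Convergence is better than in the chosen route.
- Against: in A7 the new stereocentre is alpha to a masked aldehyde and bears an aryl group. Ring–chain tautomerism exposes an alpha-aryl aldehyde that enolises easily. The deoxygenation passes through an oxocarbenium ion at C2 that can lose the C3 proton and erase the stereocentre. A5, an ortho-oxygenated arylacetaldehyde, is prone to self-condensation, and its ortho substituent makes facial control in the enamine step harder.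
- Comparison: overall length is similar once A5 and A6 are made. The chosen route keeps the stereocentre away from any carbonyl group from lactol 8 up to the final quinone.

**Alternative 3: annulation of a symmetric aryne by a chiral bromo alkoxide.**
- Disconnection: O1–C8a and C4–C4a are cut. This gives bromo alcohol A8 and aryne precursor A9.
- Forward key step: the alkoxide of A8 adds to the aryne released from A9 by fluoride, and the aryl anion displaces bromide (6-exo-tet) to give chroman A10, which is identical with 20.
- For: it converges on the same late intermediate and shares the three-step endgame. The symmetric aryne removes any regiochemical question. The key step is metal-free and all arene oxygens are in place beforehand, which is an advantage over the chosen route.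
- Against: the alkoxide of A8 can displace its own bromide before it meets the short-lived aryne. The aryl anion is protonated by any alcohol present much faster than it alkylates. Ring closure by this anionic sequence onto an alkyl halide is not an established way to make chromans. A8 also needs its own asymmetric synthesis.
- Comparison: the chosen benzannulation is also a stretch, but each of its elementary events (alkyne insertion, CO insertion, electrocyclisation) is individually established. Its chiral building block 7 comes from one catalytic step.

Key step: step 9

## Remarks before the steps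

- Remark on step 3: the sense of induction is assigned by analogy with cyclic enones, where the (S)-ligand delivers the aryl group to the face that here gives the (4S)-lactone. If the sense were opposite, (R)-BINAP would be used and nothing else would change.
- Remark on 17: because of its volatility and limited shelf life it is made fresh (step 8) rather than purchased.
- Remark on 18: the η6 complex is written in the compound list as its two components joined by a dot.

## Route

Step 1
Reactants: 1 2,3-dimethoxyphenol
Product: 2 1,2-dimethoxy-3-(methoxymethoxy)benzene
Conditions: MOMCl, iPr2NEt, CH2Cl2, 0 °C to rt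
Reagents that add atoms: chloromethyl methyl ether, COCCl
Why: O-alkylation of the phenol to its methoxymethyl acetal (Williamson-type etherification); the acetal directs the lithiation of step 2, survives organometallic, hydride and basic conditions, and is removed by mild acid in step 11.

Step 2
Reactants: 2 1,2-dimethoxy-3-(methoxymethoxy)benzene
Product: 5 [3,4-dimethoxy-2-(methoxymethoxy)phenyl]boronic acid, via aryllithium 3 (not isolated), via lithium aryltriisopropoxyborate 4 (not isolated)
Conditions: n-BuLi, TMEDA, THF, 0 °C; B(OiPr)3, −78 °C to rt; aq NH4Cl
Reagents that add atoms: triisopropyl borate, CC(C)OB(OC(C)C)OC(C)C; water, O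
Why: Directed ortho-metalation, in which the acetal oxygens chelate lithium and steer deprotonation to the only free position ortho to the OMOM group, followed by borate trapping. The weakly acidic NH4Cl hydrolysis frees the boronic acid without cleaving the acetal.

Step 3
Reactants: 5 [3,4-dimethoxy-2-(methoxymethoxy)phenyl]boronic acid; 6 furan-2(5H)-one
Product: 7 (4S)-4-[3,4-dimethoxy-2-(methoxymethoxy)phenyl]dihydrofuran-2(3H)-one
Conditions: 5 (1.5 equiv), [Rh(OH)((S)-BINAP)]2 (1.5 mol %), dioxane/H2O 10:1, 40 °C
Reagents that add atoms: none
Why: Hayashi–Miyaura asymmetric conjugate arylation: transmetalation gives an aryl complex of monovalent rhodium, the butenolide C=C bond inserts into the Rh–aryl bond with its enantioface chosen by the BINAP ligand, and water releases the lactone and regenerates Rh–OH. The (S)-ligand is expected to set (4S), the centre that becomes C3 of 22. The preformed hydroxo complex allows a low temperature, which limits protodeboronation of the ortho-alkoxy boronic acid.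

Step 4
Reactants: 7 (4S)-4-[3,4-dimethoxy-2-(methoxymethoxy)phenyl]dihydrofuran-2(3H)-one
Product: 8 (4S)-4-[3,4-dimethoxy-2-(methoxymethoxy)phenyl]tetrahydrofuran-2-ol (anomeric mixture)
Conditions: iBu2AlH, CH2Cl2, −78 °C; aq potassium sodium tartrate
Reagents that add atoms: none
Why: Partial hydride reduction of a lactone to the lactol; at −78 °C the tetrahedral aluminium hemiacetal persists until the quench, so over-reduction is avoided. The stereocentre is beta to the carbonyl and cannot enolise.

Step 5
Reactants: 8 (4S)-4-[3,4-dimethoxy-2-(methoxymethoxy)phenyl]tetrahydrofuran-2-ol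
Product: 10 (2S)-2-[3,4-dimethoxy-2-(methoxymethoxy)phenyl]pent-4-yn-1-ol, via open-chain hydroxy aldehyde 9 (not isolated)
Conditions: dimethyl (1-diazo-2-oxopropyl)phosphonate, K2CO3, MeOH, 0 °C to rt
Reagents that add atoms: dimethyl (1-diazo-2-oxopropyl)phosphonate, CC(=O)C(=[N+]=[N-])P(=O)(OC)OC
Why: Ohira–Bestmann (Seyferth–Gilbert) alkynylation of the lactol through its ring-opened aldehyde 9; the added carbon becomes the terminal alkyne carbon, the future C8a. The mild carbonate conditions leave the beta stereocentre and the acetal untouched.

Step 6
Reactants: 10 (2S)-2-[3,4-dimethoxy-2-(methoxymethoxy)phenyl]pent-4-yn-1-ol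
Product: 11 pentacarbonyl{(5S)-5-[3,4-dimethoxy-2-(methoxymethoxy)phenyl]tetrahydro-2H-pyran-2-ylidene}chromium
Conditions: Cr(CO)6, hν, THF, rt, giving Cr(CO)5(THF); then 10, THF, rt, dark
Reagents that add atoms: chromium hexacarbonyl, O=C=[Cr](=C=O)(=C=O)(=C=O)(=C=O)=C=O
Why: Cycloisomerisation of an alkynol to a cyclic Fischer carbene on zerovalent chromium: the Cr(CO)5 fragment turns the terminal alkyne into a vinylidene ligand, the tethered hydroxyl adds to its electrophilic alpha carbon in a six-membered closure, and proton transfer to the beta carbon gives the 2-oxacyclohexylidene complex. This forms ring C of the target and leaves the stereocentre untouched.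

Step 7
Reactants: 11 pentacarbonyl{(5S)-5-[3,4-dimethoxy-2-(methoxymethoxy)phenyl]tetrahydro-2H-pyran-2-ylidene}chromium
Product: 14 pentacarbonyl{(5S)-5-[3,4-dimethoxy-2-(methoxymethoxy)phenyl]-3-methylidenetetrahydro-2H-pyran-2-ylidene}chromium, via lithiated carbene 12 (not isolated), via Mannich base 13 (not isolated)
Conditions: n-BuLi, THF, −78 °C; CH2=NMe2+ I−, −78 to 0 °C; SiO2, CH2Cl2, rt
Reagents that add atoms: N,N-dimethylmethyleneiminium iodide, C=[N+](C)C.[I-]
Why: Mannich-type alpha-methylenation of a Fischer carbene: the alpha-CH2 next to the carbene carbon is strongly acidic, anion 12 adds to the iminium ion to give 13, and the remaining acidic alpha-hydrogen allows E1cB loss of dimethylamine on silica, which also retains the amine. C5 is not alpha to the carbene and keeps its configuration.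

Step 8
Reactants: 15 2-chloro-1,1-dimethoxyethane
Product: 17 methoxyacetylene, via sodium methoxyacetylide 16 (not isolated)
Conditions: NaNH2 (3 equiv), liquid NH3, −33 °C; sat. aq NaCl, −20 °C; distilled into cold THF
Reagents that add atoms: none
Why: Twofold base-induced elimination (loss of HCl and of methanol) gives the acetylide 16, which is protonated on quenching. The low-boiling ynol ether is distilled directly into the solvent of step 9 and used at once.

Step 9
Reactants: 14 pentacarbonyl{(5S)-5-[3,4-dimethoxy-2-(methoxymethoxy)phenyl]-3-methylidenetetrahydro-2H-pyran-2-ylidene}chromium; 17 methoxyacetylene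
Product: 19 (3S)-3-[3,4-dimethoxy-2-(methoxymethoxy)phenyl]-7-methoxy-3,4-dihydro-2H-chromen-6-ol, via tricarbonylchromium arene complex 18 (not isolated)
Conditions: 17 (3 equiv), degassed THF, 50 °C, sealed tube; then air, daylight, CH2Cl2, rt
Reagents that add atoms: none
Why: Dötz benzannulation of an alkenyl(alkoxy)carbene chromium complex with an alkyne, here with the alkene exocyclic to the oxacycle and an ynol ether as the alkyne. Loss of one CO from 14 lets 17 bind and insert into the Cr=C bond with its CH terminus bonding to the carbene carbon (future C8a) and its methoxy-bearing carbon becoming the new carbene carbon; the small hydrogen and oxygen stabilisation of the new carbene both favour this sense. CO insertion then gives a chromium-bound vinylketene whose ketene carbon is the future C6. Ring A closes by a thermal six-electron electrocyclisation of that ketene carbon onto the exocyclic methylene carbon (future C5), and tautomerisation of the cyclohexadienone gives the phenol as complex 18, from which air removes the metal. C8a–C8, C7–C6 and C6–C5 are thus formed in one operation, and the required pattern (OMe at C7, H at C8, OH at C6 para to O1) follows from the insertion sense; cyclisation also needs the alkenyl arm, not the ring oxygen, syn to the new carbene carbon, which is the normal outcome for alkoxycarbenes. No stereocentre is formed, and the existing one (future C3) lies two atoms from the nearest reacting carbon. If the donor-stabilised alkoxy(dienyl)carbene takes up CO slowly under heat, irradiation under CO, which drives the same ketene formation and closure for dienyl(alkoxy)carbenes, is the first adjustment.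

Step 10
Reactants: 19 (3S)-3-[3,4-dimethoxy-2-(methoxymethoxy)phenyl]-7-methoxy-3,4-dihydro-2H-chromen-6-ol
Product: 20 (3S)-3-[3,4-dimethoxy-2-(methoxymethoxy)phenyl]-6,7-dimethoxy-3,4-dihydro-2H-chromene
Conditions: MeI, K2CO3, acetone, reflux
Reagents that add atoms: iodomethane, CI
Why: Williamson O-methylation of the only free phenol; the O2′ oxygen is still masked as its acetal, so only the C6 oxygen is alkylated.

Step 11
Reactants: 20 (3S)-3-[3,4-dimethoxy-2-(methoxymethoxy)phenyl]-6,7-dimethoxy-3,4-dihydro-2H-chromene
Product: 21 6-[(3S)-6,7-dimethoxy-3,4-dihydro-2H-chromen-3-yl]-2,3-dimethoxyphenol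
Conditions: HCl (cat.), MeOH, 40 °C
Reagents that add atoms: none
Why: Acid-catalysed acetal exchange with methanol removes the methoxymethyl group; the aryl methyl ethers, the chroman ether and the non-enolisable stereocentre are stable to these conditions.

Step 12
Reactants: 21 6-[(3S)-6,7-dimethoxy-3,4-dihydro-2H-chromen-3-yl]-2,3-dimethoxyphenol
Product: 22 5-[(3S)-6,7-dimethoxy-3,4-dihydro-2H-chromen-3-yl]-2,3-dimethoxycyclohexa-2,5-diene-1,4-dione
Conditions: (KSO3)2NO (2.5 equiv), aq KH2PO4, acetone/H2O, rt
Reagents that add atoms: potassium nitrosodisulfonate, [K+].[K+].[O-]S(=O)(=O)N([O])S(=O)(=O)[O-]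
Why: Teuber oxidation: one nitrosodisulfonate radical abstracts the phenolic hydrogen, a second couples at the free para position C5′, and loss of imidodisulfonate gives the para-quinone. Only ring B carries a free hydroxyl, so ring A is not oxidised, and the buffered medium avoids base-induced enolisation at C3.

## Compound list

1 | 2,3-dimethoxyphenol | COc1cccc(O)c1OC | starting material
2 | 1,2-dimethoxy-3-(methoxymethoxy)benzene | COCOc1cccc(OC)c1OC | intermediate
3 | [3,4-dimethoxy-2-(methoxymethoxy)phenyl]lithium | [Li]c1ccc(OC)c(OC)c1OCOC | intermediate (not isolated)
4 | lithium [3,4-dimethoxy-2-(methoxymethoxy)phenyl]tri(propan-2-yloxy)borate | [Li+].CC(C)O[B-](OC(C)C)(OC(C)C)c1ccc(OC)c(OC)c1OCOC | intermediate (not isolated)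
5 | [3,4-dimethoxy-2-(methoxymethoxy)phenyl]boronic acid | OB(O)c1ccc(OC)c(OC)c1OCOC | intermediate
6 | furan-2(5H)-one | O=C1OCC=C1 | starting material
7 | (4S)-4-[3,4-dimethoxy-2-(methoxymethoxy)phenyl]dihydrofuran-2(3H)-one | O=C1C[C@@H](c2ccc(OC)c(OC)c2OCOC)CO1 | intermediate
8 | (4S)-4-[3,4-dimethoxy-2-(methoxymethoxy)phenyl]tetrahydrofuran-2-ol, anomeric mixture | OC1C[C@@H](c2ccc(OC)c(OC)c2OCOC)CO1 | intermediate
9 | (3S)-3-[3,4-dimethoxy-2-(methoxymethoxy)phenyl]-4-hydroxybutanal | O=CC[C@@H](c1ccc(OC)c(OC)c1OCOC)CO | intermediate (not isolated)
10 | (2S)-2-[3,4-dimethoxy-2-(methoxymethoxy)phenyl]pent-4-yn-1-ol | C#CC[C@@H](c1ccc(OC)c(OC)c1OCOC)CO | intermediate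
11 | pentacarbonyl{(5S)-5-[3,4-dimethoxy-2-(methoxymethoxy)phenyl]tetrahydro-2H-pyran-2-ylidene}chromium | O=C=[Cr](=C=O)(=C=O)(=C=O)(=C=O)=C1CC[C@@H](c2ccc(OC)c(OC)c2OCOC)CO1 | intermediate
12 | lithium salt of 11 deprotonated at C3 of the pyranylidene ring (vinylchromate form) | [Li+].O=C=[Cr-](=C=O)(=C=O)(=C=O)(=C=O)C1=CC[C@@H](c2ccc(OC)c(OC)c2OCOC)CO1 | intermediate (not isolated)
13 | pentacarbonyl{(5S)-5-[3,4-dimethoxy-2-(methoxymethoxy)phenyl]-3-[(dimethylamino)methyl]tetrahydro-2H-pyran-2-ylidene}chromium, both C3 epimers | CN(C)CC1C[C@@H](c2ccc(OC)c(OC)c2OCOC)COC1=[Cr](=C=O)(=C=O)(=C=O)(=C=O)=C=O | intermediate (not isolated)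
14 | pentacarbonyl{(5S)-5-[3,4-dimethoxy-2-(methoxymethoxy)phenyl]-3-methylidenetetrahydro-2H-pyran-2-ylidene}chromium | C=C1C[C@@H](c2ccc(OC)c(OC)c2OCOC)COC1=[Cr](=C=O)(=C=O)(=C=O)(=C=O)=C=O | intermediate
15 | 2-chloro-1,1-dimethoxyethane (chloroacetaldehyde dimethyl acetal) | COC(CCl)OC | starting material
16 | sodium methoxyacetylide | [Na+].[C-]#COC | intermediate (not isolated)
17 | methoxyacetylene (methoxyethyne) | COC#C | intermediate
18 | tricarbonyl{η6-(3S)-3-[3,4-dimethoxy-2-(methoxymethoxy)phenyl]-7-methoxy-3,4-dihydro-2H-chromen-6-ol}chromium, metal on ring A | COCOc1c([C@H]2COc3cc(OC)c(O)cc3C2)ccc(OC)c1OC.O=C=[Cr](=C=O)=C=O | intermediate (not isolated)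
19 | (3S)-3-[3,4-dimethoxy-2-(methoxymethoxy)phenyl]-7-methoxy-3,4-dihydro-2H-chromen-6-ol | COCOc1c([C@H]2COc3cc(OC)c(O)cc3C2)ccc(OC)c1OC | intermediate
20 | (3S)-3-[3,4-dimethoxy-2-(methoxymethoxy)phenyl]-6,7-dimethoxy-3,4-dihydro-2H-chromene | COCOc1c([C@H]2COc3cc(OC)c(OC)cc3C2)ccc(OC)c1OC | intermediate
21 | 6-[(3S)-6,7-dimethoxy-3,4-dihydro-2H-chromen-3-yl]-2,3-dimethoxyphenol | COc1ccc([C@H]2COc3cc(OC)c(OC)cc3C2)c(O)c1OC | intermediate
22 | 5-[(3S)-6,7-dimethoxy-3,4-dihydro-2H-chromen-3-yl]-2,3-dimethoxycyclohexa-2,5-diene-1,4-dione | COC1=C(OC)C(=O)C([C@H]2COc3cc(OC)c(OC)cc3C2)=CC1=O | target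

## Step count and the least certain steps

Total step count: 12. Longest linear sequence: 11 steps (steps 1 to 7 and 9 to 12, from 1); step 8 is a one-step side branch.

**Step 9 (key step).** The most likely failure is that the sequence stalls after alkyne insertion. The ynol ether places a donor oxygen on the new carbene carbon, and this stabilised alkoxy(dienyl)carbene may not take up CO, or the ynol ether may oligomerise on chromium. A second risk is migration of the exocyclic double bond of 14 into the ring before annulation. Fallback, from 14 back to 20: the ynol ether is replaced by a terminal alkyne that carries the C7 oxygen in latent form as a carbon substituent. Benzannulation of 14 with 3,3-diethoxyprop-1-yne under the same thermal conditions should place the acetal carbon next to the CO-derived carbon, as terminal alkynes normally do. After air decomplexation this would give (3S)-7-(diethoxymethyl)-3-[3,4-dimethoxy-2-(methoxymethoxy)phenyl]-3,4-dihydro-2H-chromen-6-ol F1. Brief treatment with pyridinium p-toluenesulfonate in wet acetone should hydrolyse the diethyl acetal much faster than the aryl methoxymethyl ether, giving the salicylaldehyde (3S)-3-[3,4-dimethoxy-2-(methoxymethoxy)phenyl]-6-hydroxy-3,4-dihydro-2H-chromene-7-carbaldehyde F2. Dakin oxidation (H2O2, aq NaOH, under argon) would exchange the formyl group for hydroxyl and give the catechol (3S)-3-[3,4-dimethoxy-2-(methoxymethoxy)phenyl]-3,4-dihydro-2H-chromene-6,7-diol F3. Double methylation with MeI and K2CO3 then rejoins the route at 20.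

**Step 3.** Protodeboronation of the electron-rich, ortho-substituted boronic acid may outrun transmetalation. The ortho acetal may also slow insertion, and the butenolide may suffer hydrolytic ring opening, so conversion and enantioselectivity could both be low. Fallback, from 5 back to 7: Suzuki–Miyaura coupling of 5 with 4-bromofuran-2(5H)-one (Pd(PPh3)4, a zerovalent palladium catalyst, K3PO4, THF) would give the achiral butenolide 4-[3,4-dimethoxy-2-(methoxymethoxy)phenyl]furan-2(5H)-one F4. Copper hydride catalysed asymmetric conjugate reduction (Cu(OAc)2, p-tol-BINAP of the appropriate hand, polymethylhydrosiloxane, t-BuOH, toluene) would then deliver hydride to C4 and give 7. The stereocentre is set by reduction instead of arylation.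

**Step 6.** Vinylidene formation on chromium may be slow compared with alkyne oligomerisation and with decay of Cr(CO)5(THF). The six-membered closure is also less favourable than the five-membered one, so conversion to 11 may be poor. Fallback, from 10 back to 11: anti-Markovnikov hydroboration of the alkyne with dicyclohexylborane and oxidative work-up (NaBO3) would give the lactol (5S)-5-[3,4-dimethoxy-2-(methoxymethoxy)phenyl]tetrahydro-2H-pyran-2-ol F5. Oxidation with TEMPO and PhI(OAc)2 would give the lactone (5S)-5-[3,4-dimethoxy-2-(methoxymethoxy)phenyl]tetrahydro-2H-pyran-2-one F6. Addition of the pentacarbonylchromate dianion K2[Cr(CO)5] (from Cr(CO)6 and KC8) to the lactone carbonyl at −78 °C and deoxygenation with Me3SiCl, the metalate route known for amides and lactones, would give carbene 11 without a vinylidene stage.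

**Step 7.** The liberated dimethylamine or anion 12 may add in Michael fashion to the very electrophilic product 14. The amine may also attack the carbene carbon, and base may move the exocyclic double bond into the ring. Fallback, from 11 back to 14: an aldol–dehydration sequence that releases no amine. Anion 12 (n-BuLi, THF, −78 °C) would be added to monomeric formaldehyde (from cracked paraformaldehyde) to give the aldol adduct pentacarbonyl{(5S)-5-[3,4-dimethoxy-2-(methoxymethoxy)phenyl]-3-(hydroxymethyl)tetrahydro-2H-pyran-2-ylidene}chromium F7. Mesylation and elimination in one flask (MsCl, Et3N, CH2Cl2, 0 °C) would then give 14.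

## Further compounds

F1 | step 9 | (3S)-7-(diethoxymethyl)-3-[3,4-dimethoxy-2-(methoxymethoxy)phenyl]-3,4-dihydro-2H-chromen-6-ol | COCOc1c([C@H]2COc3cc(C(OCC)OCC)c(O)cc3C2)ccc(OC)c1OC
F2 | step 9 | (3S)-3-[3,4-dimethoxy-2-(methoxymethoxy)phenyl]-6-hydroxy-3,4-dihydro-2H-chromene-7-carbaldehyde | COCOc1c([C@H]2COc3cc(C=O)c(O)cc3C2)ccc(OC)c1OC
F3 | step 9 | (3S)-3-[3,4-dimethoxy-2-(methoxymethoxy)phenyl]-3,4-dihydro-2H-chromene-6,7-diol | COCOc1c([C@H]2COc3cc(O)c(O)cc3C2)ccc(OC)c1OC
F4 | step 3 | 4-[3,4-dimethoxy-2-(methoxymethoxy)phenyl]furan-2(5H)-one | O=C1C=C(c2ccc(OC)c(OC)c2OCOC)CO1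
F5 | step 6 | (5S)-5-[3,4-dimethoxy-2-(methoxymethoxy)phenyl]tetrahydro-2H-pyran-2-ol | OC1CC[C@@H](c2ccc(OC)c(OC)c2OCOC)CO1
F6 | step 6 | (5S)-5-[3,4-dimethoxy-2-(methoxymethoxy)phenyl]tetrahydro-2H-pyran-2-one | O=C1CC[C@@H](c2ccc(OC)c(OC)c2OCOC)CO1
F7 | step 7 | pentacarbonyl{(5S)-5-[3,4-dimethoxy-2-(methoxymethoxy)phenyl]-3-(hydroxymethyl)tetrahydro-2H-pyran-2-ylidene}chromium | OCC1C[C@@H](c2ccc(OC)c(OC)c2OCOC)COC1=[Cr](=C=O)(=C=O)(=C=O)(=C=O)=C=O
A1 | alternative 1 | 6,7-dimethoxy-2H-chromene | COc1cc2OCC=Cc2cc1OC
A2 | alternative 1 | 2,3-dimethoxycyclohexa-2,5-diene-1,4-dione | COC1=C(OC)C(=O)C=CC1=O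
A3 | alternative 1 | cis-8-hydroxy-2,3,9,10-tetramethoxypterocarpan | COc1cc2OC[C@H]3[C@@H](c2cc1OC)Oc1c(OC)c(OC)c(O)cc13
A4 | alternative 1 | 5-[(3S)-6,7-dimethoxy-3,4-dihydro-2H-chromen-3-yl]-2,3-dimethoxybenzene-1,4-diol | COc1c(O)cc([C@H]2COc3cc(OC)c(OC)cc3C2)c(O)c1OC
A5 | alternative 2 | 2-[2-(benzyloxy)-3,4-dimethoxyphenyl]acetaldehyde | O=CCc1ccc(OC)c(OC)c1OCc1ccccc1
A6 | alternative 2 | 4,5-dimethoxy-2-[(phenylsulfonyl)methyl]phenol | COc1cc(O)c(CS(=O)(=O)c2ccccc2)cc1OC
A7 | alternative 2 | (3S)-3-[2-(benzyloxy)-3,4-dimethoxyphenyl]-6,7-dimethoxy-3,4-dihydro-2H-chromen-2-ol, anomeric mixture | COc1ccc([C@H]2C(O)Oc3cc(OC)c(OC)cc3C2)c(OCc2ccccc2)c1OC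
A8 | alternative 3 | (2S)-3-bromo-2-[3,4-dimethoxy-2-(methoxymethoxy)phenyl]propan-1-ol | OC[C@@H](CBr)c1ccc(OC)c(OC)c1OCOC
A9 | alternative 3 | 4,5-dimethoxy-2-(trimethylsilyl)phenyl trifluoromethanesulfonate | COc1cc(OS(=O)(=O)C(F)(F)F)c([Si](C)(C)C)cc1OC
A10 | alternative 3 | (3S)-3-[3,4-dimethoxy-2-(methoxymethoxy)phenyl]-6,7-dimethoxy-3,4-dihydro-2H-chromene, identical with 20 | COCOc1c([C@H]2COc3cc(OC)c(OC)cc3C2)ccc(OC)c1OC
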